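Draw the blue run's target curve first, from its slope at the start to the level it runs into, then carry that level as a concentration to the flasks at 0.020 M.

common to all: gas 0.69 mM (held)

| run | starting material | second nucleophile | temperature | remark | time |
|---|---|---|---|---|---|
| blue | 0.030 M | 5 equiv | 25 °C | run made earlier |  |
| alpha | 0.020 M | 5.00 equiv | 25 °C |  | 12 h |
| beta | 0.020 M | 5.00 equiv |  | at 25 °C until 4.0 h, from then on at 75 °C | 12 h |
| epsilon | 0.020 M | 5.00 equiv | 75 °C |  | 12 h |
| zeta | 0.020 M | 5.00 equiv | 50 °C |  | 12 h |

blue run (percent of the starting material charged)

| time / h | target / % | starting material / % |
|---|---|---|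
| 0.133 | 1.9 | 96.6 |
| 0.333 | 3.2 | 91.2 |
| 0.667 | 4.7 | 82.2 |
| 1.00 | 5.9 | 72.1 |
| 1.33 | 8.7 | 64.1 |
| 2.00 | 7.7 | 50.6 |
| 2.50 | 8.7 | 41.9 |

(each reading ± 0.5 percentage points)

- the analysis behind the earlier runs scatters by 0.5 percentage points, standard deviation
- at the start none of the gas is in solution
- the earlier runs do not show what temperature does; that part of a forecast is a guess

1. which flask leads in amount of target, in percent of the starting material charged ("all alike" within 1.5 percentage points) (alpha / beta / epsilon / zeta / all alike)
2. how much target is there at the end, in percent of the starting material charged: alpha
3. how much target is there at the end, in percent of the starting material charged: beta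
4. how much target is there at the end, in percent of the starting material charged: epsilon
5. how much target is there at the end, in percent of the starting material charged: zeta

Start with the starting material, which in the blue run falls to 41.9% by 2.50 h; reckoned as a first-order fall, that gives k = 0.348 h⁻¹, a lifetime of 2.87 h. The first target reading, 1.9% at 0.133 h, gives a starting slope of 0.143 h⁻¹ in fractions of the charge. The readings from 1.33 h on average 8.37%, each with a scatter of 0.5 percentage points. Extend the starting slope until it meets that level and the knee falls at 0.586 h, earlier than the lifetime, so the curve bends while the blue run still reads 82.2% of starting material at 0.667 h.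

Now read the flat part. Assume that the making of target goes with the starting material; the starting material falls from 64.1% to 41.9% while the target stays level, so the loss of target must fall with it. That makes the loss a step between target and starting material, and the level a quasi-steady state. Making and loss then both carry the starting material, which cancels, and what remains is a fixed concentration of target. Call it the standing level c*, the target concentration at which making and loss balance: as read from these scattered blue readings, c* = 2.51 mM. At 0.020 M, c* means 12.5% of the charge for alpha, where the blue rate reckons 1.54% of the starting material left at 12 h, so I take that as my estimate for alpha's end. The earlier runs are silent on temperature, so my guess leaves c* unshifted for the warmer flasks.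

The forecast stands lower than this reckoning, at 4% for alpha, 3% for beta, 3% for epsilon and 3% for zeta, with all alike as its answer: “Heating speeds both steps, so all flasks should finish low and similar”.

The flasks end at 15.3% for alpha, 18.4% for beta, 13.7% for epsilon and 22.4% for zeta, so zeta leads.

    starting material ⇌ intermediate (K = 0.150, k = 7.19 × 10⁻⁵ s⁻¹, Ea = 87.0 kJ mol⁻¹, ΔH = −45.0 kJ mol⁻¹)
    first nucleophile + intermediate → target (k = 85.3 L mol⁻¹ s⁻¹, Ea = 48.0 kJ mol⁻¹)
    second nucleophile + intermediate → other capture product (k = 0.325 L mol⁻¹ s⁻¹, Ea = 40.0 kJ mol⁻¹)
    starting material + target → side product (k = 0.0142 L mol⁻¹ s⁻¹, Ea = 64.0 kJ mol⁻¹)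
    gas ⇌ first nucleophile, rate k5*(csat - [first nucleophile]) (kL = 0.0158 s⁻¹)
    (constants at 25 °C)

Take away the loss of starting material + target to side product and alpha ends at 61.2% instead of 15.3%, which makes that step the main reason for the target alpha lacks. Alpha holds 3.06 mM of target against the c* of 2.51 mM read from the blue run. For beta's recipe at 0.080 M of starting material, c* gives 3.14%, and that flask ends at 2.74%, against 18.4% in beta.

Readings and results were generated by integration for substances that don't exist; noise was put on by code.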